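**Retrosynthetic overview**

- The strategy rests on the 1,4-diketone C1(=O)–C6–Cα–C7(=O)Ar, read as the cleavage product of a cyclobutene C1=C7. C1 is the carbonyl carbon of the six-membered ring, C6 the quaternary ring carbon bearing allyl, Cα the CH(CH3) carbon, C7 the aryl ketone carbon, and C4 the CH(OMe) ring carbon.
- Target ⇒ Saegusa oxidation (C2=C3, last) ⇒ diketone ⇒ epoxidation and periodate cleavage ⇒ 8-aryl-bicyclo[4.2.0]oct-1(8)-ene ⇒ gold [2+2] of a (Z)-aryl 1,7-enyne.
- Ring order: the six-membered carbocycle and the fused cyclobutene close together in the key step (C1–C6 and Cα–C7), and the four-membered ring is then opened.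
- Enyne ⇒ Sonogashira coupling (C7–Ar), propargylation of a primary triflate (C3–C2), Evans glycolate alkylation (C4–C5, sets C4), and syn-hydromagnesiation/allylation of but-2-yn-1-ol. The last step fixes the (Z) alkene; a plain carbocupration cannot place allyl on the metal-bearing carbon with CH3 cis to the metal.

Key step: step 10

Remark: the two oxirane carbons of intermediate 21 (and the two acetal carbons of the ozonide in the fallback) are written without configuration, since both become carbonyl carbons.

**Route**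

Step 1
Reactants: 1 but-2-yn-1-ol; 2 allyl bromide
Product: 4 (2Z)-2-(prop-2-en-1-yl)but-2-en-1-ol, via alkenylmagnesium alkoxide 3 (not isolated)
Conditions: i-BuMgCl (2.1 equiv), Cp2TiCl2 (5 mol%), Et2O, 0 °C to rt; then 2, CuI (10 mol%), THF, 0 °C to rt; aq NH4Cl
Reagents that add atoms: none
Why: Titanocene-catalysed syn-hydromagnesiation of the 2-alkyn-1-ol alkoxide should place Mg at C2 and H at C3 on the same side, and copper-catalysed allylation of the alkenyl Grignard with retention then leaves CH3 cis to CH2OH, the (Z) geometry that later becomes the C6/Cα relationship.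

Step 2
Reactants: 4 (2Z)-2-(prop-2-en-1-yl)but-2-en-1-ol
Product: 5 (4Z)-4-(iodomethyl)hexa-1,4-diene
Conditions: PPh3, I2, imidazole, CH2Cl2, 0 °C, dark
Reagents that add atoms: iodine, II
Why: Appel-type iodination of a primary allylic alcohol proceeds by SN2 displacement of the oxyphosphonium group and should not touch the alkene geometry.

Step 3
Reactants: 6 (4S)-4-benzyl-1,3-oxazolidin-2-one; 7 methoxyacetyl chloride
Product: 9 (4S)-4-benzyl-3-(methoxyacetyl)-1,3-oxazolidin-2-one, via lithiated oxazolidinone 8 (not isolated)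
Conditions: n-BuLi, THF, −78 °C; then 7, −78 to 0 °C
Reagents that add atoms: none
Why: N-acylation of the lithiated Evans auxiliary with an acid chloride is standard and leaves the auxiliary stereocentre untouched.

Step 4
Reactants: 9 (4S)-4-benzyl-3-(methoxyacetyl)-1,3-oxazolidin-2-one; 5 (4Z)-4-(iodomethyl)hexa-1,4-diene
Product: 11 (4S)-4-benzyl-3-[(2R,4Z)-2-methoxy-4-(prop-2-en-1-yl)hex-4-enoyl]-1,3-oxazolidin-2-one, via sodium enolate 10 (not isolated)
Conditions: NaN(SiMe3)2, THF, −78 °C; then 5 (2.5 equiv), −78 to −45 °C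
Reagents that add atoms: none
Why: Evans-type asymmetric glycolate alkylation: the chelated sodium (Z)-enolate should be alkylated by the primary allylic iodide (SN2) on the face opposite the benzyl group, which sets the methoxy-bearing carbon (future C4) as (R) in the imide.

Step 5
Reactants: 11 (4S)-4-benzyl-3-[(2R,4Z)-2-methoxy-4-(prop-2-en-1-yl)hex-4-enoyl]-1,3-oxazolidin-2-one
Product: 12 (2R,4Z)-2-methoxy-4-(prop-2-en-1-yl)hex-4-en-1-ol
Conditions: LiBH4, H2O (1.1 equiv), Et2O, 0 °C
Reagents that add atoms: none
Why: Reductive cleavage of the N-acyloxazolidinone by borohydride should give the primary alcohol without enolisation of the α-alkoxy centre and release the auxiliary for recovery.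

Step 6
Reactants: 12 (2R,4Z)-2-methoxy-4-(prop-2-en-1-yl)hex-4-en-1-ol
Product: 13 (2R,4Z)-2-methoxy-4-(prop-2-en-1-yl)hex-4-en-1-yl trifluoromethanesulfonate
Conditions: Tf2O, 2,6-lutidine, CH2Cl2, −78 °C; used at once
Reagents that add atoms: trifluoromethanesulfonic anhydride, O=S(=O)(OS(=O)(=O)C(F)(F)F)C(F)(F)F
Why: O-triflation of a primary alcohol with a hindered base at low temperature gives a leaving group reactive enough for SN2 at a β-alkoxy carbon.

Step 7
Reactants: 13 (2R,4Z)-2-methoxy-4-(prop-2-en-1-yl)hex-4-en-1-yl trifluoromethanesulfonate; 14 1-(trimethylsilyl)propyne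
Product: 16 [(5S,7Z)-5-methoxy-7-(prop-2-en-1-yl)non-7-en-1-yn-1-yl]trimethylsilane, via 3-lithio-1-(trimethylsilyl)propyne 15 (not isolated)
Conditions: 14, n-BuLi, THF, −78 to −20 °C; then 13, −78 to −20 °C
Reagents that add atoms: none
Why: SN2 alkylation of the silyl-capped propargyllithium, which reacts at its CH2 terminus because the silyl group suppresses allenyl attack, should form C3–C2; the stereocentre is untouched and only its descriptor changes from R to S.

Step 8
Reactants: 16 [(5S,7Z)-5-methoxy-7-(prop-2-en-1-yl)non-7-en-1-yn-1-yl]trimethylsilane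
Product: 17 (5S,7Z)-5-methoxy-7-(prop-2-en-1-yl)non-7-en-1-yne
Conditions: K2CO3 (0.2 equiv), MeOH, rt
Reagents that add atoms: none
Why: Base-catalysed methanolysis (protodesilylation) of the alkynyl C–Si bond is selective and mild.

Step 9
Reactants: 17 (5S,7Z)-5-methoxy-7-(prop-2-en-1-yl)non-7-en-1-yne; 18 4-iodo-1,2-dimethoxybenzene
Product: 19 4-[(5S,7Z)-5-methoxy-7-(prop-2-en-1-yl)non-7-en-1-yn-1-yl]-1,2-dimethoxybenzene
Conditions: Pd(PPh3)2Cl2 (2 mol%), CuI (4 mol%), Et3N, THF, rt
Reagents that add atoms: none
Why: Sonogashira coupling of a terminal alkyne with an aryl iodide should proceed at room temperature, and the isolated alkenes are inert.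

Step 10
Reactants: 19 4-[(5S,7Z)-5-methoxy-7-(prop-2-en-1-yl)non-7-en-1-yn-1-yl]-1,2-dimethoxybenzene
Product: 20 (4S,6R,7S)-8-(3,4-dimethoxyphenyl)-4-methoxy-7-methyl-6-(prop-2-en-1-yl)bicyclo[4.2.0]oct-1(8)-ene
Conditions: [(t-Bu)2(2-biphenylyl)P]Au(NCMe)SbF6 (3 mol%), CH2Cl2, 0 °C to rt
Reagents that add atoms: none
Why: The cationic phosphine complex of monovalent gold π-activates the alkyne, the C6=Cα alkene attacks C1 in a 6-exo-dig closure of the six-membered ring to give a cyclopropyl gold carbene with the carbene at benzylic C7, and a 1,2-shift of Cα from C1 to C7 (cyclopropylcarbinyl-to-cyclobutyl ring expansion) followed by loss of the gold fragment closes the four-membered ring as the C1=C7 cyclobutene. The closest known reaction type is the gold- or platinum-catalysed intramolecular [2+2] cycloaddition of aryl-substituted 1,7-enynes to bicyclo[4.2.0]oct-1(8)-enes. C6 should be set by the C4 stereocentre through a chair-like tether with OMe equatorial and allyl pseudoaxial, since the other face would place OMe and allyl syn-diaxial; Cα is set by the (Z) alkene geometry, because both new bonds form on one alkene face so that CH3 ends up cis to C5 and trans to allyl. The step needs ring expansion to win over arene trapping of the cation at Cα (formal [4+2]), proton loss from the doubly allylic CH2 and single-cleavage rearrangement; the donor 3,4-dimethoxyphenyl group stabilises charge at C7 and speeds the shift, the cation at Cα is only secondary, and the tether length disfavours endo closure. The remote allyl alkene would have to form an eight-membered ring and should not compete.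

Step 11
Reactants: 20 (4S,6R,7S)-8-(3,4-dimethoxyphenyl)-4-methoxy-7-methyl-6-(prop-2-en-1-yl)bicyclo[4.2.0]oct-1(8)-ene
Product: 22 (2R,4S)-2-[(2S)-1-(3,4-dimethoxyphenyl)-1-oxopropan-2-yl]-4-methoxy-2-(prop-2-en-1-yl)cyclohexan-1-one, via cyclobutene epoxide 21 (not isolated)
Conditions: mCPBA (1.0 equiv), NaHCO3, CH2Cl2, −20 °C; then H5IO6, THF/H2O, 0 °C
Reagents that add atoms: 3-chloroperoxybenzoic acid, O=C(OO)c1cccc(Cl)c1; water, O
Why: Prilezhaev epoxidation should select the strained, tetrasubstituted, aryl-conjugated cyclobutene over the monosubstituted allyl alkene, and periodic acid should then open the strained benzylic epoxide to the diol and cleave it (Malaprade glycol cleavage) to the two ketones without touching C6 or Cα.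

Step 12
Reactants: 22 (2R,4S)-2-[(2S)-1-(3,4-dimethoxyphenyl)-1-oxopropan-2-yl]-4-methoxy-2-(prop-2-en-1-yl)cyclohexan-1-one
Product: 24 {[(4S,6R)-6-[(2S)-1-(3,4-dimethoxyphenyl)-1-oxopropan-2-yl]-4-methoxy-6-(prop-2-en-1-yl)cyclohex-1-en-1-yl]oxy}trimethylsilane, via lithium enolate 23 (not isolated)
Conditions: LiN(i-Pr)2 (1.1 equiv), Me3SiCl (premixed, internal quench), THF, −78 °C
Reagents that add atoms: chlorotrimethylsilane, C[Si](C)(C)Cl
Why: Kinetic enolate formation with in situ silylation: the C1 ketone can enolise only toward C2 because C6 is quaternary, whereas the only α-hydrogen of the aryl ketone sits on Cα, a hindered methine next to the quaternary centre, and immediate O-silylation should suppress aldol closure onto the aryl ketone.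

Step 13
Reactants: 24 {[(4S,6R)-6-[(2S)-1-(3,4-dimethoxyphenyl)-1-oxopropan-2-yl]-4-methoxy-6-(prop-2-en-1-yl)cyclohex-1-en-1-yl]oxy}trimethylsilane
Product: 25 (4R,6R)-6-[(2S)-1-(3,4-dimethoxyphenyl)-1-oxopropan-2-yl]-4-methoxy-6-(prop-2-en-1-yl)cyclohex-2-en-1-one (target)
Conditions: Pd(OAc)2 (1.1 equiv), MeCN, rt
Reagents that add atoms: none
Why: Saegusa–Ito oxidation: the palladium enolate formed from the silyl enol ether undergoes β-hydride elimination to the C2=C3 enone; no stereocentre is touched and the C4 descriptor changes from S to R only through the priority rules.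

**Compound list**

1 | but-2-yn-1-ol | CC#CCO | starting material
2 | allyl bromide | C=CCBr | starting material
3 | chloromagnesium (2E)-2-(chloromagnesio)but-2-en-1-olate | C/C=C(/[Mg]Cl)CO[Mg]Cl | intermediate
4 | (2Z)-2-(prop-2-en-1-yl)but-2-en-1-ol | C/C=C(/CC=C)CO | intermediate
5 | (4Z)-4-(iodomethyl)hexa-1,4-diene | C/C=C(/CC=C)CI | intermediate
6 | (4S)-4-benzyl-1,3-oxazolidin-2-one | O=C1OC[C@H](Cc2ccccc2)N1 | starting material
7 | methoxyacetyl chloride | COCC(=O)Cl | starting material
8 | lithium salt of (4S)-4-benzyl-1,3-oxazolidin-2-one (N-lithiated) | [Li]N1[C@@H](Cc2ccccc2)COC1=O | intermediate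
9 | (4S)-4-benzyl-3-(methoxyacetyl)-1,3-oxazolidin-2-one | COCC(=O)N1[C@@H](Cc2ccccc2)COC1=O | intermediate
10 | sodium (Z)-enolate of 9 | CO/C=C(\O[Na])N1[C@@H](Cc2ccccc2)COC1=O | intermediate
11 | (4S)-4-benzyl-3-[(2R,4Z)-2-methoxy-4-(prop-2-en-1-yl)hex-4-enoyl]-1,3-oxazolidin-2-one | C/C=C(/CC=C)C[C@@H](OC)C(=O)N1[C@@H](Cc2ccccc2)COC1=O | intermediate
12 | (2R,4Z)-2-methoxy-4-(prop-2-en-1-yl)hex-4-en-1-ol | C/C=C(/CC=C)C[C@@H](OC)CO | intermediate
13 | (2R,4Z)-2-methoxy-4-(prop-2-en-1-yl)hex-4-en-1-yl trifluoromethanesulfonate | C/C=C(/CC=C)C[C@@H](OC)COS(=O)(=O)C(F)(F)F | intermediate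
14 | 1-(trimethylsilyl)propyne | CC#C[Si](C)(C)C | starting material
15 | 3-lithio-1-(trimethylsilyl)propyne | [Li]CC#C[Si](C)(C)C | intermediate
16 | [(5S,7Z)-5-methoxy-7-(prop-2-en-1-yl)non-7-en-1-yn-1-yl]trimethylsilane | C/C=C(/CC=C)C[C@@H](OC)CCC#C[Si](C)(C)C | intermediate
17 | (5S,7Z)-5-methoxy-7-(prop-2-en-1-yl)non-7-en-1-yne | C/C=C(/CC=C)C[C@@H](OC)CCC#C | intermediate
18 | 4-iodo-1,2-dimethoxybenzene | COc1ccc(I)cc1OC | starting material
19 | 4-[(5S,7Z)-5-methoxy-7-(prop-2-en-1-yl)non-7-en-1-yn-1-yl]-1,2-dimethoxybenzene | C/C=C(/CC=C)C[C@@H](OC)CCC#Cc1ccc(OC)c(OC)c1 | intermediate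
20 | (4S,6R,7S)-8-(3,4-dimethoxyphenyl)-4-methoxy-7-methyl-6-(prop-2-en-1-yl)bicyclo[4.2.0]oct-1(8)-ene | C=CC[C@]12C[C@@H](OC)CCC1=C(c3ccc(OC)c(OC)c3)[C@H]2C | intermediate
21 | 1,8-epoxide of 20 (oxirane carbons undefined) | C=CC[C@]12C[C@@H](OC)CCC13OC3(c4ccc(OC)c(OC)c4)[C@H]2C | intermediate
22 | (2R,4S)-2-[(2S)-1-(3,4-dimethoxyphenyl)-1-oxopropan-2-yl]-4-methoxy-2-(prop-2-en-1-yl)cyclohexan-1-one | C=CC[C@]1([C@H](C)C(=O)c2ccc(OC)c(OC)c2)C[C@@H](OC)CCC1=O | intermediate
23 | lithium enolate of 22 (C1–O–Li, C1=C2) | C=CC[C@]1([C@H](C)C(=O)c2ccc(OC)c(OC)c2)C[C@@H](OC)CC=C1O[Li] | intermediate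
24 | {[(4S,6R)-6-[(2S)-1-(3,4-dimethoxyphenyl)-1-oxopropan-2-yl]-4-methoxy-6-(prop-2-en-1-yl)cyclohex-1-en-1-yl]oxy}trimethylsilane | C=CC[C@]1([C@H](C)C(=O)c2ccc(OC)c(OC)c2)C[C@@H](OC)CC=C1O[Si](C)(C)C | intermediate
25 | (4R,6R)-6-[(2S)-1-(3,4-dimethoxyphenyl)-1-oxopropan-2-yl]-4-methoxy-6-(prop-2-en-1-yl)cyclohex-2-en-1-one | C=CC[C@]1([C@H](C)C(=O)c2ccc(OC)c(OC)c2)C[C@@H](OC)C=CC1=O | target

**Step count and risks**

Total steps: 13. Longest linear sequence: 12 steps (steps 1, 2 and 4 to 13 from but-2-yn-1-ol; step 3 is a one-step side branch).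

Steps most likely to fail:

1. Step 10. The cyclopropyl gold carbene may be diverted before ring expansion, through attack of the electron-rich arene on the cationic Cα (formal [4+2]), proton loss from the doubly allylic CH2, or skeletal rearrangement. Closure may also occur on both alkene faces, and the product cyclobutene may isomerise under traces of acid. The fallback keeps the bond set but introduces the aryl group after the ring is built. It sets out from terminal alkyne 17, which is brominated with N-bromosuccinimide and AgNO3 (cat.) in acetone to the bromoalkyne (5S,7Z)-1-bromo-5-methoxy-7-(prop-2-en-1-yl)non-7-en-1-yne F1. This is cyclised with the same gold catalyst (haloalkyne–alkene [2+2], with no arene to intercept the cation and a halogen lone pair stabilising C7) to the bromocyclobutene (4S,6R,7S)-8-bromo-4-methoxy-7-methyl-6-(prop-2-en-1-yl)bicyclo[4.2.0]oct-1(8)-ene F2. Suzuki–Miyaura coupling of F2 with (3,4-dimethoxyphenyl)boronic acid (Pd(PPh3)4, K3PO4, dioxane/H2O) comes back to the route at cyclobutene 20.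

2. Step 11. The strained benzylic epoxide may undergo an acid-promoted semipinacol shift (ring contraction or expansion to a ketone) faster than hydrolytic opening, or the diol may resist glycol cleavage. The fallback replaces epoxidation by a cycloaddition-based cleavage. It sets out from cyclobutene 20, which is treated with ozone in CH2Cl2 at −78 °C, dosed to the end-point of the dye Sudan Red 7B so that the more electron-rich tetrasubstituted alkene is consumed before the allyl group. This forms the bridged secondary ozonide (1,2,4-trioxolane spanning C1 and C7) F3, and reduction with PPh3 comes back to the route at diketone 22.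

3. Step 12. The base may also deprotonate Cα of the aryl ketone, with loss of configuration or double silylation, and the C2 enolate may close onto the aryl ketone in an intramolecular aldol before it is silylated. The fallback avoids a preformed enolate. It sets out from diketone 22, which is dehydrogenated directly with 2-iodoxybenzoic acid in DMSO at 65 °C; this acts on the cyclohexanone CH2–CH2 unit through its enol and comes back to the route at target 25, bypassing 24 and step 13.

**Further compounds**

F1 | step 10 | (5S,7Z)-1-bromo-5-methoxy-7-(prop-2-en-1-yl)non-7-en-1-yne | C/C=C(/CC=C)C[C@@H](OC)CCC#CBr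
F2 | step 10 | (4S,6R,7S)-8-bromo-4-methoxy-7-methyl-6-(prop-2-en-1-yl)bicyclo[4.2.0]oct-1(8)-ene | C=CC[C@]12C[C@@H](OC)CCC1=C(Br)[C@H]2C
F3 | step 11 | secondary ozonide of 20 (1,2,4-trioxolane bridging C1 and C7, acetal carbons undefined) | C=CC[C@]12C[C@@H](OC)CCC1(OO3)OC3(c4ccc(OC)c(OC)c4)[C@H]2C
F0 | step 12 | none | none
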